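**Plan**

1. Cuts, numbering the cyclohexene C1 (carbinol) to C6 and the cyclopentane C1' (quaternary), C2' (=CH2): (i) the caffeate C–O bond at C1, with C1 taken back to a ketone; (ii) the ring C2=C3 double bond as an aldol condensation (C2 is alpha to the C1 carbonyl, C3 becomes an aldehyde carbon), which opens the ring to a 3,3-disubstituted 5-oxoheptanal; (iii) the bond between the two quaternary carbons C5 and C1' as an anionic oxy-Cope shift.
2. Enabling feature: in the opened form the unit O=C3–C4–C5–C1'–C2'=CH2 is a delta,epsilon-unsaturated aldehyde, the product pattern of a [3,3] shift of a 1,5-dien-3-ol. Quaternary C5 sits between both carbonyl arms, so only the six-membered aldol closure is possible.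
3. Forward: the cyclopentene part (Weinreb amide 5) and a masked ethyl ketone (alkyne 8) give an ynone, then the alcohol, then the Z-dienol 12. One flask then forms the C5–C1' bond, the exocyclic methylene and, by aldol condensation, the cyclohexenone, the only ring made in the route. Reduction, acylation with silyl-protected caffeic acid and desilylation follow.
4. Stereochemistry: one stereocentre is set by catalysis (transfer hydrogenation of ynone 10). The chair [3,3] shift relays it, together with the Z-olefin geometry, to both quaternary carbons and consumes it. The C1 carbinol is set last by a reagent-controlled CBS reduction.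

Key step: step 9

Remark: 2-methylcyclopent-2-en-1-one (1), racemic hex-5-yn-3-ol (6) and caffeic acid (19) are taken as purchasable; the ketone is carried as an acyclic dimethyl ketal because the CH2CHO arm and the exocyclic methylene of the rearranged product would be expected to close by a Prins/ene path under the stronger acid that a cyclic ketal needs.

**Route**

Step 1
Reactants: 1 2-methylcyclopent-2-en-1-one
Product: 3 2-methylcyclopent-1-en-1-yl trifluoromethanesulfonate, via lithium enolate 2 (not isolated)
Conditions: Li (2.1 equiv), NH3(l)/THF, t-BuOH (1 equiv), −78 °C; evaporate NH3; then PhNTf2, THF, 0 °C to rt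
Reagents that add atoms: N-phenyl-bis(trifluoromethanesulfonimide) O=S(=O)(N(c1ccccc1)S(=O)(=O)C(F)(F)F)C(F)(F)F
Why: Dissolving-metal reduction of the enone gives the lithium enolate regiospecifically at the methyl-bearing carbon, and its O-sulfonylation (enol triflate synthesis by enolate trapping) fixes the tetrasubstituted double bond.

Step 2
Reactants: 3 2-methylcyclopent-1-en-1-yl trifluoromethanesulfonate
Product: 4 ethyl 2-(2-methylcyclopent-1-en-1-yl)acetate
Conditions: BrZnCH2CO2Et (from BrCH2CO2Et, Zn, THF), Pd(PPh3)4 (5 mol %), THF, 60 °C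
Reagents that add atoms: ethyl bromoacetate BrCC(=O)OCC (used as its zinc reagent CCOC(=O)C[Zn]Br)
Why: Negishi-type Pd-catalysed cross-coupling of the enol triflate with the Reformatsky zinc enolate forms the ring–CH2 bond at the triflate carbon without moving the double bond.

Step 3
Reactants: 4 ethyl 2-(2-methylcyclopent-1-en-1-yl)acetate
Product: 5 N-methoxy-N-methyl-2-(2-methylcyclopent-1-en-1-yl)acetamide
Conditions: MeNH(OMe)·HCl, i-PrMgCl, THF, −20 to 0 °C
Reagents that add atoms: N,O-dimethylhydroxylamine hydrochloride CNOC.Cl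
Why: Aminolysis of the ester by the magnesium amide of N,O-dimethylhydroxylamine (Weinreb amide synthesis) prepares an acylating agent that accepts only one nucleophile.

Step 4
Reactants: 6 hex-5-yn-3-ol (racemic)
Product: 7 hex-5-yn-3-one
Conditions: Dess–Martin periodinane, CH2Cl2, 0 °C to rt
Reagents that add atoms: none
Why: Dess–Martin oxidation of the secondary alcohol runs near neutrality, which should avoid base-induced isomerisation of the beta,gamma-alkynyl ketone to the allenyl ketone.

Step 5
Reactants: 7 hex-5-yn-3-one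
Product: 8 4,4-dimethoxyhex-1-yne
Conditions: HC(OMe)3, MeOH, TsOH·H2O (cat.), rt; NaOMe quench
Reagents that add atoms: trimethyl orthoformate COC(OC)OC; methanol CO
Why: Acid-catalysed ketalisation driven by the orthoformate as water scavenger; the acyclic dimethyl ketal should survive the basic steps ahead yet hydrolyse at about pH 4.

Step 6
Reactants: 8 4,4-dimethoxyhex-1-yne; 5 N-methoxy-N-methyl-2-(2-methylcyclopent-1-en-1-yl)acetamide
Product: 10 6,6-dimethoxy-1-(2-methylcyclopent-1-en-1-yl)oct-3-yn-2-one, via lithium acetylide 9 (not isolated)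
Conditions: n-BuLi, THF, −78 °C; then 5, −78 to 0 °C; aq. NH4Cl (neutral work-up)
Reagents that add atoms: none
Why: Acylation of the lithium acetylide by the Weinreb amide stops at the ketone because the chelated tetrahedral adduct survives until work-up (Weinreb ketone synthesis).

Step 7
Reactants: 10 6,6-dimethoxy-1-(2-methylcyclopent-1-en-1-yl)oct-3-yn-2-one
Product: 11 (2S)-6,6-dimethoxy-1-(2-methylcyclopent-1-en-1-yl)oct-3-yn-2-ol
Conditions: Ru[(S,S)-TsNCH(Ph)CH(Ph)NH](p-cymene) (1 mol %), i-PrOH, rt
Reagents that add atoms: none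
Why: Noyori asymmetric transfer hydrogenation of an alkynyl ketone, in which the alkynyl group takes the place of the aryl group of the usual model so that the (S,S)-catalyst should give the 2S alcohol; the base-free catalyst should leave the skipped olefin in place.

Step 8
Reactants: 11 (2S)-6,6-dimethoxy-1-(2-methylcyclopent-1-en-1-yl)oct-3-yn-2-ol
Product: 12 (2S,3Z)-6,6-dimethoxy-4-methyl-1-(2-methylcyclopent-1-en-1-yl)oct-3-en-2-ol
Conditions: MeMgBr (5 equiv), Fe(acac)3 (20 mol %), THF, −78 to 0 °C; aq. NH4Cl/NH3 (pH 8)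
Reagents that add atoms: methylmagnesium bromide C[Mg]Br
Why: Iron-catalysed, alkoxide-directed syn-carbomagnesiation of a propargylic alcohol should deliver methyl to the distal alkyne carbon and magnesium to the proximal one, so that protonation gives the Z-trisubstituted olefin with the ketal-bearing CH2 cis to the carbinol carbon.

Step 9
Reactants: 12 (2S,3Z)-6,6-dimethoxy-4-methyl-1-(2-methylcyclopent-1-en-1-yl)oct-3-en-2-ol
Product: 17 (5S)-2,5-dimethyl-5-[(1S)-1-methyl-2-methylidenecyclopentyl]cyclohex-2-en-1-one, via potassium enolate 13 (not isolated), via aldehyde ketal 14 (not isolated), via keto aldehyde 15 (not isolated), via aldol 16 (not isolated)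
Conditions: KH (2 equiv), 18-crown-6 (2 equiv), THF, 0 °C to rt; then AcOH/H2O (buffer, pH 4), 0 °C; then KOH, MeOH, rt to 40 °C
Reagents that add atoms: water O
Why: KH/18-crown-6 turns 12 into a free potassium alkoxide that should undergo an anionic oxy-Cope ([3,3]) shift through a chair transition state with the oxido group equatorial; because the Z-olefin places the ketal-bearing CH2 axial and the ring olefin places its methyl axial, the C2 configuration of 12 is relayed to both new quaternary centres (3R in the chain, 1S in the cyclopentane) while the bond between them, the exocyclic methylene and the aldehyde enolate 13 are formed. The acetic acid buffer protonates 13 to 14 and hydrolyses the acyclic dimethyl ketal to keto aldehyde 15 at an acidity too low for a Prins/ene closure of the aldehyde onto the methylidene group. KOH/MeOH then brings about the intramolecular aldol condensation: the enolate on the ethyl side of the ketone adds to the aldehyde in a 6-(enolendo)-exo-trig closure to give 16, and E1cB loss of water creates the ring C=C bond of 17. The closest known reaction types are the anionic oxy-Cope rearrangement of acyclic 1,5-dien-3-ols and the base-mediated cyclisation of 1,5-keto aldehydes to cyclohexenones (second half of a Robinson annulation). The step needs the [3,3] shift to outrun cleavage of the alkoxide and the aldol to choose one of four enolate/carbonyl pairings: the allyl anion that cleavage would release is unstabilised, and the quaternary carbon between the two carbonyl arms leaves only the six-membered closure open, every other pairing leading to a four-membered ring. Both stereocentres are quaternary and cannot epimerise under the basic conditions.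

Step 10
Reactants: 17 (5S)-2,5-dimethyl-5-[(1S)-1-methyl-2-methylidenecyclopentyl]cyclohex-2-en-1-one
Product: 18 (1S,5S)-2,5-dimethyl-5-[(1S)-1-methyl-2-methylidenecyclopentyl]cyclohex-2-en-1-ol
Conditions: (R)-2-methyl-CBS-oxazaborolidine (20 mol %), catecholborane, toluene, −78 °C
Reagents that add atoms: none
Why: Corey–Bakshi–Shibata reduction under reagent control: with the (R)-catalyst the ketone should bind with the 2-methylalkenyl side as the large group, so that hydride adds to the face that gives the 1S alcohol, cis to the cyclopentyl group.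

Step 11
Reactants: 19 caffeic acid, (2E)-3-(3,4-dihydroxyphenyl)prop-2-enoic acid
Product: 21 (2E)-3-{3,4-bis[(tert-butyldimethylsilyl)oxy]phenyl}prop-2-enoic acid, via tris-silyl compound 20 (not isolated)
Conditions: TBSCl (3.3 equiv), imidazole, DMF, rt; then AcOH/THF/H2O, rt
Reagents that add atoms: tert-butyldimethylsilyl chloride CC(C)(C)[Si](C)(C)Cl
Why: Silylation of both phenols and the acid, followed by selective hydrolysis of the much more labile silyl ester under mild aqueous acid, should leave the bis-silyl ether acid.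

Step 12
Reactants: 18 (1S,5S)-2,5-dimethyl-5-[(1S)-1-methyl-2-methylidenecyclopentyl]cyclohex-2-en-1-ol; 21 (2E)-3-{3,4-bis[(tert-butyldimethylsilyl)oxy]phenyl}prop-2-enoic acid
Product: 22 (1S,5S)-2,5-dimethyl-5-[(1S)-1-methyl-2-methylidenecyclopentyl]cyclohex-2-en-1-yl (2E)-3-{3,4-bis[(tert-butyldimethylsilyl)oxy]phenyl}prop-2-enoate
Conditions: DCC, DMAP (cat.), CH2Cl2, 0 °C to rt
Reagents that add atoms: none
Why: Steglich esterification (carbodiimide activation, DMAP acyl transfer) acylates the allylic alcohol at oxygen, so C1 keeps its configuration.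

Step 13
Reactants: 22 (1S,5S)-2,5-dimethyl-5-[(1S)-1-methyl-2-methylidenecyclopentyl]cyclohex-2-en-1-yl (2E)-3-{3,4-bis[(tert-butyldimethylsilyl)oxy]phenyl}prop-2-enoate
Product: 23 (1S,5S)-2,5-dimethyl-5-[(1S)-1-methyl-2-methylidenecyclopentyl]cyclohex-2-en-1-yl (2E)-3-(3,4-dihydroxyphenyl)prop-2-enoate
Conditions: Bu4NF, AcOH, THF, 0 °C
Reagents that add atoms: none
Why: Fluoride cleaves the two aryl silyl ethers, and acetic acid buffers the phenoxides so that the allylic ester and the catechol should stay intact.

**Compound list**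

1 | 2-methylcyclopent-2-en-1-one | CC1=CCCC1=O | starting material
2 | lithium 2-methylcyclopent-1-en-1-olate | CC1=C(O[Li])CCC1 | intermediate
3 | 2-methylcyclopent-1-en-1-yl trifluoromethanesulfonate | CC1=C(OS(=O)(=O)C(F)(F)F)CCC1 | intermediate
4 | ethyl 2-(2-methylcyclopent-1-en-1-yl)acetate | CCOC(=O)CC1=C(C)CCC1 | intermediate
5 | N-methoxy-N-methyl-2-(2-methylcyclopent-1-en-1-yl)acetamide | CON(C)C(=O)CC1=C(C)CCC1 | intermediate
6 | hex-5-yn-3-ol (racemic) | CCC(O)CC#C | starting material
7 | hex-5-yn-3-one | CCC(=O)CC#C | intermediate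
8 | 4,4-dimethoxyhex-1-yne | CCC(OC)(OC)CC#C | intermediate
9 | (4,4-dimethoxyhex-1-yn-1-yl)lithium | CCC(OC)(OC)CC#C[Li] | intermediate
10 | 6,6-dimethoxy-1-(2-methylcyclopent-1-en-1-yl)oct-3-yn-2-one | CCC(OC)(OC)CC#CC(=O)CC1=C(C)CCC1 | intermediate
11 | (2S)-6,6-dimethoxy-1-(2-methylcyclopent-1-en-1-yl)oct-3-yn-2-ol | CC1=C(C[C@H](O)C#CCC(OC)(OC)CC)CCC1 | intermediate
12 | (2S,3Z)-6,6-dimethoxy-4-methyl-1-(2-methylcyclopent-1-en-1-yl)oct-3-en-2-ol | CC1=C(C[C@H](O)/C=C(/C)CC(OC)(OC)CC)CCC1 | intermediate
13 | potassium enolate (C1=C2 enolate) of aldehyde 14 | C=C1CCC[C@]1(C)[C@@](CC(OC)(OC)CC)(C)C=C[O-].[K+] | intermediate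
14 | (3S)-5,5-dimethoxy-3-methyl-3-[(1S)-1-methyl-2-methylidenecyclopentyl]heptanal | C=C1CCC[C@]1(C)[C@@](CC(OC)(OC)CC)(C)CC=O | intermediate
15 | (3S)-3-methyl-3-[(1S)-1-methyl-2-methylidenecyclopentyl]-5-oxoheptanal | C=C1CCC[C@]1(C)[C@@](CC(=O)CC)(C)CC=O | intermediate
16 | (5S)-3-hydroxy-2,5-dimethyl-5-[(1S)-1-methyl-2-methylidenecyclopentyl]cyclohexan-1-one (mixture at C2 and C3) | C=C1CCC[C@]1(C)[C@@]1(C)CC(O)C(C)C(=O)C1 | intermediate
17 | (5S)-2,5-dimethyl-5-[(1S)-1-methyl-2-methylidenecyclopentyl]cyclohex-2-en-1-one | C=C1CCC[C@]1(C)[C@@]1(C)CC=C(C)C(=O)C1 | intermediate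
18 | (1S,5S)-2,5-dimethyl-5-[(1S)-1-methyl-2-methylidenecyclopentyl]cyclohex-2-en-1-ol | C=C1CCC[C@]1(C)[C@@]1(C)CC=C(C)[C@@H](O)C1 | intermediate
19 | caffeic acid, (2E)-3-(3,4-dihydroxyphenyl)prop-2-enoic acid | OC(=O)/C=C/c1ccc(O)c(O)c1 | starting material
20 | tert-butyldimethylsilyl (2E)-3-{3,4-bis[(tert-butyldimethylsilyl)oxy]phenyl}prop-2-enoate | CC(C)(C)[Si](C)(C)OC(=O)/C=C/c1ccc(O[Si](C)(C)C(C)(C)C)c(O[Si](C)(C)C(C)(C)C)c1 | intermediate
21 | (2E)-3-{3,4-bis[(tert-butyldimethylsilyl)oxy]phenyl}prop-2-enoic acid | OC(=O)/C=C/c1ccc(O[Si](C)(C)C(C)(C)C)c(O[Si](C)(C)C(C)(C)C)c1 | intermediate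
22 | (1S,5S)-2,5-dimethyl-5-[(1S)-1-methyl-2-methylidenecyclopentyl]cyclohex-2-en-1-yl (2E)-3-{3,4-bis[(tert-butyldimethylsilyl)oxy]phenyl}prop-2-enoate | C=C1CCC[C@]1(C)[C@@]1(C)CC=C(C)[C@@H](OC(=O)/C=C/c2ccc(O[Si](C)(C)C(C)(C)C)c(O[Si](C)(C)C(C)(C)C)c2)C1 | intermediate
23 | (1S,5S)-2,5-dimethyl-5-[(1S)-1-methyl-2-methylidenecyclopentyl]cyclohex-2-en-1-yl (2E)-3-(3,4-dihydroxyphenyl)prop-2-enoate | C=C1CCC[C@]1(C)[C@@]1(C)CC=C(C)[C@@H](OC(=O)/C=C/c2ccc(O)c(O)c2)C1 | target

**Count and risks**

Total step count: 13. Longest linear sequence: 10 steps (1, 2, 3, 6, 7, 8, 9, 10, 12, 13).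

Steps most likely to fail:

Step 9. What may go wrong: loss of stereochemical fidelity in the [3,3] shift (a boat transition state or a chair with axial oxido group, both made more competitive because the Z-olefin forces the long ketal-bearing arm axial while two fully substituted carbons are joined), or premature loss of the acid-labile dimethyl ketal on the way to 12. Fallback: the olefin geometry and the roles of the two arms are exchanged, so that only a methyl group is axial and no ketal is needed. This does not remove the risk of alkoxide cleavage, which is judged smaller because the allyl anion released would be unstabilised. The fallback sets out from Weinreb amide 5 and comes back at keto aldehyde 15. Carboalumination of commercial tert-butyl(but-3-yn-1-yloxy)dimethylsilane (Me3Al, Cp2ZrCl2 cat., CH2Cl2; then I2) should give (E)-tert-butyl[(4-iodo-3-methylbut-3-en-1-yl)oxy]dimethylsilane F1. Iodine–lithium exchange (t-BuLi, Et2O, −78 °C) and acylation with 5 should give (3E)-6-[(tert-butyldimethylsilyl)oxy]-4-methyl-1-(2-methylcyclopent-1-en-1-yl)hex-3-en-2-one F2. CBS reduction with the (R)-catalyst and catecholborane should give (2S,3E)-6-[(tert-butyldimethylsilyl)oxy]-4-methyl-1-(2-methylcyclopent-1-en-1-yl)hex-3-en-2-ol F3. KH/18-crown-6 in THF should rearrange F3 through the chair with methyl axial and the silyloxyethyl arm equatorial to (3S)-5-[(tert-butyldimethylsilyl)oxy]-3-methyl-3-[(1S)-1-methyl-2-methylidenecyclopentyl]pentanal F4, whose aldehyde arm is now the future ketone arm. EtMgBr (THF, −78 °C) should give (5S)-7-[(tert-butyldimethylsilyl)oxy]-5-methyl-5-[(1S)-1-methyl-2-methylidenecyclopentyl]heptan-3-ol F5, and Bu4NF should give (3S)-3-methyl-3-[(1S)-1-methyl-2-methylidenecyclopentyl]heptane-1,5-diol F6. Excess Dess–Martin periodinane buffered with NaHCO3 should oxidise both hydroxyl groups without acid to give 15, which is cyclised with KOH/MeOH as in the last stage of step 9.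

Step 8. What may go wrong: methyl delivery to the proximal alkyne carbon or anti addition (wrong regio- or stereochemistry of the carbometalation), or stalling through chelation of magnesium by the ketal. Fallback: syn-hydrometalation, iodination and cross-coupling replace the directed carbometalation; it sets out from 11 and comes back at 12. Silylation (TBSCl, imidazole, DMF) should give tert-butyl{[(2S)-6,6-dimethoxy-1-(2-methylcyclopent-1-en-1-yl)oct-3-yn-2-yl]oxy}dimethylsilane F7. Hydrozirconation (Cp2Zr(H)Cl, THF, rt), in which zirconium should settle on the alkyne carbon remote from the branched silyloxy-bearing carbon, followed by I2 should give tert-butyl{[(2S,3E)-4-iodo-6,6-dimethoxy-1-(2-methylcyclopent-1-en-1-yl)oct-3-en-2-yl]oxy}dimethylsilane F8. Negishi methylation (MeZnCl, Pd(PPh3)4, THF) with retention should give tert-butyl{[(2S,3Z)-6,6-dimethoxy-4-methyl-1-(2-methylcyclopent-1-en-1-yl)oct-3-en-2-yl]oxy}dimethylsilane F9, and Bu4NF should give 12.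

Step 10. What may go wrong: poor facial selectivity, because reagent control has to override the substrate bias of the pseudo-axial C5 methyl group, which hinders the approach that leads to the 1S alcohol. Fallback: substrate control and inversion replace reagent control; it sets out from 17 and comes back at 22. Reduction with NaBH4/CeCl3·7H2O (MeOH, −78 °C), in which hydride should enter mainly anti to the pseudo-axial methyl group, should give (1R,5S)-2,5-dimethyl-5-[(1S)-1-methyl-2-methylidenecyclopentyl]cyclohex-2-en-1-ol F10. Mitsunobu esterification of F10 with acid 21 (PPh3, diisopropyl azodicarboxylate, toluene, 0 °C) should invert C1 and give 22 directly.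

Further compounds
F1 | step 9 | (E)-tert-butyl[(4-iodo-3-methylbut-3-en-1-yl)oxy]dimethylsilane | C/C(CCO[Si](C)(C)C(C)(C)C)=C\I
F2 | step 9 | (3E)-6-[(tert-butyldimethylsilyl)oxy]-4-methyl-1-(2-methylcyclopent-1-en-1-yl)hex-3-en-2-one | CC1=C(CC(=O)/C=C(\C)CCO[Si](C)(C)C(C)(C)C)CCC1
F3 | step 9 | (2S,3E)-6-[(tert-butyldimethylsilyl)oxy]-4-methyl-1-(2-methylcyclopent-1-en-1-yl)hex-3-en-2-ol | CC1=C(C[C@H](O)/C=C(\C)CCO[Si](C)(C)C(C)(C)C)CCC1
F4 | step 9 | (3S)-5-[(tert-butyldimethylsilyl)oxy]-3-methyl-3-[(1S)-1-methyl-2-methylidenecyclopentyl]pentanal | C=C1CCC[C@]1(C)[C@@](CC=O)(C)CCO[Si](C)(C)C(C)(C)C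
F5 | step 9 | (5S)-7-[(tert-butyldimethylsilyl)oxy]-5-methyl-5-[(1S)-1-methyl-2-methylidenecyclopentyl]heptan-3-ol (both C3 epimers) | C=C1CCC[C@]1(C)[C@@](CC(O)CC)(C)CCO[Si](C)(C)C(C)(C)C
F6 | step 9 | (3S)-3-methyl-3-[(1S)-1-methyl-2-methylidenecyclopentyl]heptane-1,5-diol (both C5 epimers) | C=C1CCC[C@]1(C)[C@@](CC(O)CC)(C)CCO
F7 | step 8 | tert-butyl{[(2S)-6,6-dimethoxy-1-(2-methylcyclopent-1-en-1-yl)oct-3-yn-2-yl]oxy}dimethylsilane | CC1=C(C[C@H](O[Si](C)(C)C(C)(C)C)C#CCC(OC)(OC)CC)CCC1
F8 | step 8 | tert-butyl{[(2S,3E)-4-iodo-6,6-dimethoxy-1-(2-methylcyclopent-1-en-1-yl)oct-3-en-2-yl]oxy}dimethylsilane | CC1=C(C[C@H](O[Si](C)(C)C(C)(C)C)/C=C(/I)CC(OC)(OC)CC)CCC1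
F9 | step 8 | tert-butyl{[(2S,3Z)-6,6-dimethoxy-4-methyl-1-(2-methylcyclopent-1-en-1-yl)oct-3-en-2-yl]oxy}dimethylsilane | CC1=C(C[C@H](O[Si](C)(C)C(C)(C)C)/C=C(/C)CC(OC)(OC)CC)CCC1
F10 | step 10 | (1R,5S)-2,5-dimethyl-5-[(1S)-1-methyl-2-methylidenecyclopentyl]cyclohex-2-en-1-ol | C=C1CCC[C@]1(C)[C@@]1(C)CC=C(C)[C@H](O)C1
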